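The closed, stirred flask held solid G, which dissolved and went on with X to L. The three earlier runs and the five new flasks were these:

| setting | north-east | north | south-east | blue | teal | green | grey | violet |
|---|---|---|---|---|---|---|---|---|
| G | 0.016 M | 0.078 M | 0.020 M | 0.030 M | 0.030 M | 0.012 M | 0.060 M | 0.020 M |
| X | 0.024 M | 0.024 M | 0.035 M | 0.100 M | 0.0120 M | 0.0120 M | 0.100 M | 0.0240 M |
| remark | run made earlier | run made earlier | run made earlier |  |  |  |  |  |
| time |  |  |  | 1.5 h | 1.5 h | 1.5 h | 1.5 h | 1.5 h |

- north-east (time / min: L / %, G / %): 10.0: 2, 68; 20.0: 5, 48; 30.0: 13, 31; 40.0: 22, 21; 50.0: 31, 14; 60.0: 35, 9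
- north (time / min: L / %, G / %): 4.00: 1, 100; 12.0: 0, 90; 20.0: 0, 87; 30.0: 0, 86; 50.0: 6, 82; 60.0: 8, 84
- south-east (time / min: L / %, G / %): 5.00: 0, 83; 10.0: 2, 72; 20.0: 7, 49; 30.0: 17, 36; 60.0: 43, 7

(scatter of a reading: 2 percentage points)

- all flasks from highest to lowest amount of L, in percent of the G charged, at 1.5 h (blue / teal / green / grey / violet)
- the amount of L, in percent of the G charged of the flask you put first, at 1.5 h
- the amount of L, in percent of the G charged of the flask you put last, at 1.5 h

In the north run the solid levelled off with 14.0 % gone at 30.0 min, a reading of 2.20 X per G, which I took as 2. So I reckoned with the X ceiling, the X charged divided by twice the G charged, as the most L a flask can reach; below 100 %, X is the limiting reagent. For teal it was 20.0 %, for green 50.0 %, for violet 60.0 % and for grey 83.3 %, while blue, at 167 %, was limited by G. The south-east run had reached about half its ceiling at 60.0 min, so I expected the flasks to stand below their ceilings at 1.5 h.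

The north-east solid fell by 91.0 %, more than its ceiling of 75.0 %. I put that down to G merely dissolved, whereas the forecast held that “each L seems to return one X”. It gave blue > grey > violet > green > teal, with blue at 72 % and teal at 15 %. Its blue figure lies near what a straight line through the last two south-east readings gives at that time.

The flasks gave blue > grey > violet > green > teal, with blue at 92.0 % and teal at 10.9 %, so blue stood 20 percentage points above the forecast.

    X + Z → Q (k = 0.151 M⁻¹ s⁻¹)
    D → L (k = 0.0277 s⁻¹)
    Q ⇌ J (K = 0.226, k = 0.00317 s⁻¹)
    Q → D (k = 9.28 × 10⁻⁴ s⁻¹)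
    E + X ⇌ Z (K = 23.0 M⁻¹, k = 1.26 M⁻¹ s⁻¹)
    G ⇌ E, rate k6*(cs6 - [E]) while solid is left; crystals form when [E] > cs6 (solubility = 6.50 mM, k = 0.00172 s⁻¹)

Neither blue nor teal had come to rest at 1.5 h. Teal's L went on to 19.1 % at 15.0 h, just under its ceiling of 20.0 %. Blue's L reached 100 % by then, while its X stood at 40.0 % of its charge, the 40.0 % that 2 X per G leaves.

For the neighbour of teal charged with 0.030 M of X, the ceiling is 50.0 %. That flask gave 34.7 % at 1.5 h, below the ceiling, with 18 % of its X still unbound.

The readings come from a simulation on assumed constants; noise was put on by code.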